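The peak of target cannot be read off directly: the north-west flask was read at 0.0833 d, 0.167 d and 0.333 d, each reading with a scatter of 2 percentage points, so the peak has to be reckoned.

| flask | starting material | remark | time |
|---|---|---|---|
| north-west | 0.050 M | the very flask that is asked about, followed so far |  |
| west | 0.034 M | run made earlier |  |
| flask | 0.050 M |  | 15 d |

| run | time / d | target / % | starting material / % |
|---|---|---|---|
| north-west | 0.0833 | 33 | 63 |
| north-west | 0.167 | 38 | 47 |
| north-west | 0.333 | 32 | 29 |
| north-west | 0.833 | 16 | 18 |
| north-west | 1.67 | 13 | 11 |
| north-west | 4.00 | 13 | 8 |
| north-west | 8.00 | 9 | 11 |
| west | 0.0556 | 22 | 77 |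
| west | 0.125 | 31 | 60 |
| west | 0.250 | 30 | 44 |
| west | 0.625 | 15 | 28 |
| west | 1.25 | 11 | 18 |
| west | 3.00 | 9 | 12 |
| west | 6.00 | 11 | 12 |

(standard deviation of a reading: 2 percentage points)

- the best time, 15 d at the latest, for target
- the amount of target, in percent of the starting material charged, at that time
- the first time at which target reaches 18 %, in the same percent

- in percentages every species weighs as the starting material in it: one target counts as two
- what was read earlier has a scatter of 2 percentage points, one standard deviation
- a reading or a percentage of target counts all its forms, free or not

How does the starting material go? Let S and T be starting material and target as fractions of the charge. If S falls second order, 1/S − 1 grows as a·t, where a is the flask's starting rate. The first readings give a = 7.05 d⁻¹ in north-west and 5.37 d⁻¹ in west, a ratio of 1.31 against a charge ratio of 1.47, and I accept that as scatter.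

How does target go? The missing share, 1 − S − T, grows between the second and third readings. Dividing that growth by the mean T gives a loss constant λ of 4.13 d⁻¹ in north-west and 4.46 d⁻¹ in west.

Could that loss be bimolecular? Then the richer north-west flask should show the larger λ, yet it shows less than west. So I take the loss as first order, with mean λ = 4.29 d⁻¹.

When does target stop rising? It rises while making, aS², exceeds loss, λT. Call the race number G = a/λ, the starting rate of making against the constant of loss; for north-west, G = 1.64. The peak then stands where R = GS²/T equals one.

How does R drift? In north-west it falls from 1.97 at the first reading to 0.954 at the second, so I put the peak just before 0.167 d.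

But isn't the reading of 38 % suspect? I don't set the height equal to it, but I can't shed it either, since it enters λ for north-west and so G: GS² at the read S gives 36.3 %, a reckoning that carries the scatter of that reading. The late reading of 9 % lies below that, so the best time is an early one, under kinetic control rather than thermodynamic control.

The forecast says 0.17 d, 35 % and 0.8 h, and differs from me on the loss: “Target forms first, then is lost, apparently also bimolecularly”.

The flask gives 0.154 d, 37.0 % and 0.687 h.

    2 starting material ⇌ target (K = 111 L mol⁻¹, k = 0.0583 L mol⁻¹ min⁻¹)
    target ⇌ isomer of the product (K = 7.63, k = 0.00293 min⁻¹)
    crystals ⇌ target, rate k3*(cs3 - [target]) while solid is left; crystals form when [target] > cs3 (solubility = 32.0 mM, k = 0.0495 min⁻¹)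

At 0.154 d this flask holds 45.5 % of starting material and 37.0 % of target, which puts R at 0.918. The neighbour flask charged with 0.030 M takes a from west in proportion to charge, so its G is 1.10. In west, R falls from 1.45 to 0.807 between the second and third readings, so I take the mean S of those readings, 52.0 %, for the neighbour's peak. GS² then gives 29.7 %, and that neighbour flask's highest target is 29.9 %.

Readings and results come from a simulation for an exercise.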